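**Remark on the chemistry:** 2-methoxyresorcinol (1) carries only three of the four ring A oxygens, so the fourth is introduced by C–H borylation and oxidation; 4-bromo-2-methoxyphenol (10) and N,2-dimethoxy-N-methylacetamide (12) are taken as catalogue compounds, because they reach the ring B ketone 14 in two steps.

## Analysis of the target

Target 19 is a flavone: ring A (benzo) and ring C (4-pyranone) share the C4a–C8a bond, and ring B sits on C2. There is no stereocentre, and the prenyl alkene carries two identical methyl groups, so no configuration has to be set. Ring C is fully substituted (aryl at C2, methoxy at C3, carbonyl at C4), and ring A carries three different oxygens (hydroxyl at C5, prenyloxy at C7, methoxy at C8) besides O1, with C6 as its only CH. The sensitive groups are the prenyl aryl ether (acid, hydrogenation, electrophilic oxidants, Claisen shift to the free C6 on strong heating) and the two phenols, so the end of the synthesis must be mild, non-reductive and non-acidic. The hard points are the differentiation of the ring A oxygens, so that methoxy ends at C8 and not at C6 when ring C closes, and the 3-methoxy group, which classical flavone syntheses add late by oxidation and methylation. The strategy rests on reading ring C as two pieces: the four atoms O1–C8a–C4a–C4 are a salicylaldehyde, and C2–C3 are the two carbons of an alkyne that already bears ring B and the methoxy group. Aldehyde plus alkyne minus two hydrogens is exactly the chromone oxidation level, so the 3-methoxy group arrives with the alkyne, and the ring A ambiguity disappears if only one of the two oxygens ortho to the formyl group is free.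

## Retrosynthetic reasoning

**19 to 18.** The two O–H bonds at C5 and C4' are traced back to silyl ethers in 18. Triisopropylsilyl groups are chosen because their removal by a fluoride source leaves the prenyl ether untouched, and because they should survive base, magnesium-mediated formylation and the copper oxidant. The last step then has only to cleave two O–Si bonds.

**18 to 9 and 17.** Ring C is cut at O1–C2 and C3–C4, giving salicylaldehyde 9 and aryl ynol ether 17. The cut is made here because it divides the molecule into two fragments of similar size, each in its final substitution and oxidation state, and because it needs no later adjustment at C3. The forward reaction has to cleave the aldehyde C–H, insert the alkyne so that its methoxy-bearing carbon bonds to the acyl carbon, and close the C–O bond. Since O-6 of 9 is silylated, only O-2 can become O1, and the methoxy group is fixed at C8.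

**17 to 10 and 12.** The triple bond of 17 is traced to the Z enol triflate 16 by elimination, and 16 to α-methoxy ketone 14 through the chelated lithium enolate 15. Ketone 14 is cut at the aryl–carbonyl bond into aryllithium 13, from bromide 11, and Weinreb amide 12; 11 is the silyl ether of phenol 10. The gain is that the two alkyne carbons and the methoxy group come from one catalogue acyl donor, and no gaseous or unstable alkoxyacetylene has to be handled.

**9 to 7 and 8.** The prenyl O–C bond is cut to give dihydroxy aldehyde 7 and prenyl bromide 8. In 7 the 4-hydroxyl is para to the formyl group and free of hydrogen bonding, while the 2-hydroxyl is chelated, so the alkylation should take place at O-4 alone.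

**7 to 6.** The formyl C–C bond is cut, leading to the symmetric diol 6. Its two hydroxyls are equivalent and each has one free ortho carbon, so ortho-specific formylation can give only one aldehyde, and the same step removes the symmetry.

**6 to 1.** Diol 6 is traced through diacetate 5 to phenol 4, and 4 through boronate 3 to diacetate 2 and then to 1. Arene 1 lacks the oxygen para to the methoxy group, the one that becomes the 5-hydroxyl of 19. That position is the only ring carbon of 2 flanked by two hydrogens, so a sterically controlled C–H borylation followed by oxidation places the oxygen there. The acetates mask the two flanking hydroxyls, so that the silyl group can go only onto the new oxygen.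

## Alternatives that were turned down

**Alternative 1: ring A built last by cycloaddition and aromatisation.**
- Disconnection: C8–C8a and C4a–C5. Carbons C5 to C8 with their oxygens come from the tetra-oxygenated diene A3, and the dienophile is the C5=C6 bond of the monocyclic sulfinyl pyranone A2, which already carries ring B and the 3-methoxy group.
- Forward key step: the CH(OMe) terminus of A3 bonds to the β-carbon of A2, the sulfoxide leaves by syn-elimination, one alkoxy group is lost, and a desilylating work-up gives the 5,7-dihydroxy-8-methoxy flavone A1.
- For it: the polarity of diene and dienophile fixes the ring A pattern without any protecting group on ring A. The 7-hydroxyl of A1 is far more acidic than the chelated 5-hydroxyl, so alkylation with 8 should be selective, and one fluoride step then gives 19.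
- Against it: A2 is a monocyclic 4-pyranone with three different substituents on defined carbons, and its preparation would likely be longer than both fragments of the chosen route together. Its C5=C6 bond is a vinylogous ester and a weak dienophile even with the sulfinyl group. A3 is hydrolytically fragile and can react as an open-chain Mukaiyama–Michael donor without closing the ring.
- Comparison: on ring A regiochemistry it is as strong as the chosen route, and it avoids the borylation and protecting-group sequence. The chosen route offers fragments made from catalogue arenes in four to six standard steps and a ring closure that takes both fragments in their final oxidation state, with one step after it instead of two.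

**Alternative 2: ring expansion of an aurone.**
- Disconnection: O1–C2 of the flavonol A4, traced back to the benzylidene benzofuranone A5.
- Forward key step: the exocyclic alkene of A5 is dihalogenated, alcoholic alkali opens the furanone, and the phenoxide recloses on the benzylic carbon to give the 3-hydroxyflavone A4.
- For it: cheap reagents, no transition metal, an aldol condensation to make A5, ring A regiochemistry fixed in the benzofuranone, and a ring-forming event that is classical for polyoxygenated flavonols. On precedent and reagent cost it is stronger than the chosen route.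
- Against it: A4 has a 3-hydroxyl, so a methylation must follow. The alkali forces benzyl ethers, which can be removed only by hydrogenolysis or Lewis acid, so the prenyl group has to come afterwards. The 7- and 4'-hydroxyls of the resulting triol have similar acidity and could not be told apart without a second, orthogonal protecting group. The electron-rich ring A CH of A5, flanked by two benzyloxy groups, invites nuclear halogenation, and the dihalide can simply eliminate to a halo-aurone. At least four steps follow the key step.
- Comparison: the chosen route places the 3-methoxy and prenyl groups before ring closure and needs a single deprotection afterwards.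

**Alternative 3: C3 inserted as a one-carbon ylide.**
- Disconnection: C3–C4 and C2=C3. C3 with its methoxy group comes from ylide A8, and both aryl rings are held in the O-aroyl salicyloyl chloride A7.
- Forward key step: one equivalent of A8 is acylated by the acid chloride, a second deprotonates the phosphonium salt, and the acyl ylide olefinates the neighbouring aryl ester carbonyl to give A6, the bis-tert-butyldimethylsilyl ether of 19.
- For it: ring C has no regiochemical question, since C3 can only end between the two carbonyl carbons, and on this point it is stronger than the chosen route. It needs no precious metal and no acid-sensitive alkyne, and it ends with the same single fluoride step.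
- Against it: the acyl ylide is doubly stabilised and fully substituted at carbon, and it must olefinate an ester carbonyl, a reluctant Wittig acceptor. A7 is a 2,6-disubstituted benzoyl chloride beside an aryl ester, so acyl transfer to the ylide or acyl migration can compete. Making A7 from an aldehyde like 9 costs an oxidation, an O-aroylation and an acid chloride formation, plus a separate ring B acid, and the step produces stoichiometric phosphine oxide.
- Comparison: convergence is similar. The chosen route goes from 9 to the flavone in one catalytic step with loss of two hydrogens only, and accepts in exchange an alkyne class that is untested in this annulation.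

Key step: step 11

## Route

Step 1
Reactants: 1 2-methoxyresorcinol (2-methoxybenzene-1,3-diol)
Product: 2 2-methoxy-1,3-phenylene diacetate
Conditions: Ac2O, pyridine, DMAP (cat.), CH2Cl2, 0 °C to rt
Reagents that add atoms: acetic anhydride, CC(=O)OC(C)=O
Why: Acylation of both phenols; the esters mask the two hydroxyls that flank the methoxy group and can later be removed without touching an aryl silyl ether.

Step 2
Reactants: 2 2-methoxy-1,3-phenylene diacetate
Product: 4 5-hydroxy-2-methoxy-1,3-phenylene diacetate, via arylboronic ester 3 (not isolated)
Conditions: [Ir(OMe)(cod)]2 (cat.), dtbpy (cat.), B2pin2 (1.0 equiv), THF, 80 °C; then KHSO5 (as 2KHSO5·KHSO4·K2SO4), acetone–H2O, 0 °C to rt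
Reagents that add atoms: bis(pinacolato)diboron, CC1(C)OB(OC1(C)C)B1OC(C)(C)C(C)(C)O1 (boron is in 3 only); potassium peroxymonosulfate, [K+].[O-]S(=O)(=O)OO (the new oxygen)
Why: Iridium-catalysed C–H borylation is governed by sterics, so on this 1,2,3-trisubstituted arene only C5, the carbon flanked by two hydrogens, should react; ipso oxidation of the boronate then gives the phenol at that carbon under acidic conditions that spare the acetates. This is the step that supplies the fourth ring A oxygen.

Step 3
Reactants: 4 5-hydroxy-2-methoxy-1,3-phenylene diacetate
Product: 5 2-methoxy-5-(triisopropylsilyloxy)-1,3-phenylene diacetate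
Conditions: TIPSOTf, 2,6-lutidine, CH2Cl2, 0 °C
Reagents that add atoms: triisopropylsilyl trifluoromethanesulfonate, CC(C)[Si](C(C)C)(C(C)C)OS(=O)(=O)C(F)(F)F
Why: Silylation of the only free phenol; a non-nucleophilic base is used so that the aryl acetates are not transferred or cleaved.

Step 4
Reactants: 5 2-methoxy-5-(triisopropylsilyloxy)-1,3-phenylene diacetate
Product: 6 2-methoxy-5-(triisopropylsilyloxy)benzene-1,3-diol
Conditions: NH3 (7 M in MeOH), 0 °C to rt, under N2
Reagents that add atoms: none
Why: Aminolysis of aryl acetates is fast and mild, and the hindered aryl triisopropylsilyl ether should not be attacked by ammonia in methanol.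

Step 5
Reactants: 6 2-methoxy-5-(triisopropylsilyloxy)benzene-1,3-diol
Product: 7 2,4-dihydroxy-3-methoxy-6-(triisopropylsilyloxy)benzaldehyde
Conditions: MgCl2, Et3N, (CH2O)n, MeCN, 60–80 °C; dilute HCl work-up
Reagents that add atoms: paraformaldehyde (as formaldehyde), C=O
Why: Magnesium-mediated ortho-formylation (Casnati–Skattebøl): the magnesium phenoxide delivers formaldehyde to its ortho carbon and a second formaldehyde accepts hydride. The two hydroxyls of 6 are equivalent and each has one free ortho carbon, so a single aldehyde should form, and the formyl group deactivates the ring toward a second formylation.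

Step 6
Reactants: 7 2,4-dihydroxy-3-methoxy-6-(triisopropylsilyloxy)benzaldehyde; 8 prenyl bromide (1-bromo-3-methylbut-2-ene)
Product: 9 2-hydroxy-3-methoxy-4-(3-methylbut-2-en-1-yloxy)-6-(triisopropylsilyloxy)benzaldehyde
Conditions: K2CO3 (1.1 equiv), 8 (1.05 equiv), acetone, rt
Reagents that add atoms: none
Why: Williamson etherification; the 4-hydroxyl is para to the formyl group, more acidic and not hydrogen-bonded, while the 2-hydroxyl is chelated to the formyl oxygen, so one equivalent of 8 should alkylate O-4 only.

Step 7
Reactants: 10 4-bromo-2-methoxyphenol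
Product: 11 (4-bromo-2-methoxyphenoxy)triisopropylsilane
Conditions: TIPSCl, imidazole, DMF, rt
Reagents that add atoms: triisopropylsilyl chloride, CC(C)[Si](Cl)(C(C)C)C(C)C
Why: Standard silylation of a phenol; the silyl ether tolerates the organolithium and the amide and alkoxide bases that follow.

Step 8
Reactants: 11 (4-bromo-2-methoxyphenoxy)triisopropylsilane; 12 N,2-dimethoxy-N-methylacetamide
Product: 14 2-methoxy-1-[3-methoxy-4-(triisopropylsilyloxy)phenyl]ethan-1-one, via aryllithium 13 (not isolated)
Conditions: n-BuLi, THF, −78 °C; then 12, −78 to 0 °C; aq. NH4Cl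
Reagents that add atoms: none
Why: Bromine–lithium exchange followed by Weinreb ketone synthesis; the chelated tetrahedral adduct does not collapse before work-up, so over-addition is avoided.

Step 9
Reactants: 14 2-methoxy-1-[3-methoxy-4-(triisopropylsilyloxy)phenyl]ethan-1-one
Product: 16 (Z)-2-methoxy-1-[3-methoxy-4-(triisopropylsilyloxy)phenyl]ethenyl trifluoromethanesulfonate, via lithium enolate 15 (not isolated)
Conditions: LiN(SiMe3)2, THF, −78 °C; then PhNTf2, DMPU, −78 °C to rt; aq. NH4Cl
Reagents that add atoms: N-phenylbis(trifluoromethanesulfonimide), FC(F)(F)S(=O)(=O)N(c1ccccc1)S(=O)(=O)C(F)(F)F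
Why: Enol triflate formation; lithium chelated between the enolate oxygen and the methoxy oxygen gives the Z enolate, and O-sulfonylation keeps that geometry, which places the vinyl hydrogen anti to the triflate.

Step 10
Reactants: 16 (Z)-2-methoxy-1-[3-methoxy-4-(triisopropylsilyloxy)phenyl]ethenyl trifluoromethanesulfonate
Product: 17 2-methoxy-4-(methoxyethynyl)-1-(triisopropylsilyloxy)benzene
Conditions: KOtBu, THF, −78 to 0 °C; filtration through basic alumina
Reagents that add atoms: none
Why: Anti-periplanar E2 elimination of triflate from an α-alkoxy enol triflate, a known route to ynol ethers; a methyl ynol ether cannot lose an alkene by retro-ene reaction, so it should tolerate the warming of the next step.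

Step 11
Reactants: 9 2-hydroxy-3-methoxy-4-(3-methylbut-2-en-1-yloxy)-6-(triisopropylsilyloxy)benzaldehyde; 17 2-methoxy-4-(methoxyethynyl)-1-(triisopropylsilyloxy)benzene
Product: 18 3,8-dimethoxy-2-[3-methoxy-4-(triisopropylsilyloxy)phenyl]-7-(3-methylbut-2-en-1-yloxy)-5-(triisopropylsilyloxy)-4H-chromen-4-one
Conditions: [Cp*RhCl2]2 (2.5 mol%), Cu(OAc)2 (anhydrous, 2.1 equiv), Na2CO3 (2.2 equiv), 4 Å MS, ClCH2CH2Cl, 80 °C, 17 (1.5 equiv) added slowly, under N2
Reagents that add atoms: none
Why: Proposed new method: the closest known reaction type is the rhodium-catalysed oxidative annulation of salicylaldehydes with diaryl and alkyl aryl alkynes to 2,3-disubstituted chromones, and an alkoxy-substituted alkyne has not been used in it. The phenoxide of 9 binds Cp*Rh(OAc)2 (trivalent rhodium, formed from [Cp*RhCl2]2 and Cu(OAc)2), and acetate-assisted cleavage of the aldehyde C–H gives a five-membered acyl rhodacycle. Ynol ether 17 then inserts into the Rh–acyl bond: the acyl group migrates to the oxygen-bearing, electrophilic alkyne carbon (new C3–C4 bond), and rhodium takes the aryl-bearing carbon, which is the electron-rich end of the polarised ynol ether and also the position the metal prefers with alkyl aryl alkynes, so both effects should put aryl on C2 and methoxy on C3. The six-membered ring C closes by C(sp2)–O reductive elimination from the seven-membered oxarhodacycle (new O1–C2 bond), overall a formal [4+2] oxidative annulation, and two equivalents of Cu(OAc)2 return monovalent rhodium to the trivalent state. The step needs regioselective insertion (secured as described), use of O-2 and not O-6 for ring closure (secured because O-6 is silylated, which fixes methoxy at C8) and survival of the ynol ether, for which Na2CO3 and sieves remove acetic acid and water, no silver salt is used and 17 is added slowly. No stereocentre is formed.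

Step 12
Reactants: 18 3,8-dimethoxy-2-[3-methoxy-4-(triisopropylsilyloxy)phenyl]-7-(3-methylbut-2-en-1-yloxy)-5-(triisopropylsilyloxy)-4H-chromen-4-one
Product: 19 5-hydroxy-2-(4-hydroxy-3-methoxyphenyl)-3,8-dimethoxy-7-(3-methylbut-2-en-1-yloxy)-4H-chromen-4-one (5,4'-dihydroxy-3,8,3'-trimethoxy-7-prenyloxyflavone)
Conditions: Bu4NF, AcOH (1:1, 2.5 equiv each), THF, 0 °C
Reagents that add atoms: none
Why: Fluoride-mediated cleavage of both aryl O–Si bonds; the acetic acid buffer keeps the liberated phenols protonated, and the prenyl and methyl ethers are inert to fluoride.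

## Compound list

1 | 2-methoxyresorcinol | COc1c(O)cccc1O | starting material
2 | 2-methoxy-1,3-phenylene diacetate | COc1c(OC(C)=O)cccc1OC(C)=O | intermediate
3 | 2-methoxy-5-(4,4,5,5-tetramethyl-1,3,2-dioxaborolan-2-yl)-1,3-phenylene diacetate | COc1c(OC(C)=O)cc(B2OC(C)(C)C(C)(C)O2)cc1OC(C)=O | intermediate (not isolated)
4 | 5-hydroxy-2-methoxy-1,3-phenylene diacetate | COc1c(OC(C)=O)cc(O)cc1OC(C)=O | intermediate
5 | 2-methoxy-5-(triisopropylsilyloxy)-1,3-phenylene diacetate | COc1c(OC(C)=O)cc(O[Si](C(C)C)(C(C)C)C(C)C)cc1OC(C)=O | intermediate
6 | 2-methoxy-5-(triisopropylsilyloxy)benzene-1,3-diol | COc1c(O)cc(O[Si](C(C)C)(C(C)C)C(C)C)cc1O | intermediate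
7 | 2,4-dihydroxy-3-methoxy-6-(triisopropylsilyloxy)benzaldehyde | COc1c(O)cc(O[Si](C(C)C)(C(C)C)C(C)C)c(C=O)c1O | intermediate
8 | prenyl bromide (1-bromo-3-methylbut-2-ene) | CC(C)=CCBr | starting material
9 | 2-hydroxy-3-methoxy-4-(3-methylbut-2-en-1-yloxy)-6-(triisopropylsilyloxy)benzaldehyde | COc1c(OCC=C(C)C)cc(O[Si](C(C)C)(C(C)C)C(C)C)c(C=O)c1O | intermediate
10 | 4-bromo-2-methoxyphenol | COc1cc(Br)ccc1O | starting material
11 | (4-bromo-2-methoxyphenoxy)triisopropylsilane | COc1cc(Br)ccc1O[Si](C(C)C)(C(C)C)C(C)C | intermediate
12 | N,2-dimethoxy-N-methylacetamide | COCC(=O)N(C)OC | starting material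
13 | [3-methoxy-4-(triisopropylsilyloxy)phenyl]lithium | [Li]c1ccc(O[Si](C(C)C)(C(C)C)C(C)C)c(OC)c1 | intermediate (not isolated)
14 | 2-methoxy-1-[3-methoxy-4-(triisopropylsilyloxy)phenyl]ethan-1-one | COCC(=O)c1ccc(O[Si](C(C)C)(C(C)C)C(C)C)c(OC)c1 | intermediate
15 | lithium (Z)-2-methoxy-1-[3-methoxy-4-(triisopropylsilyloxy)phenyl]ethen-1-olate | [Li+].CO/C=C(\[O-])c1ccc(O[Si](C(C)C)(C(C)C)C(C)C)c(OC)c1 | intermediate (not isolated)
16 | (Z)-2-methoxy-1-[3-methoxy-4-(triisopropylsilyloxy)phenyl]ethenyl trifluoromethanesulfonate | CO/C=C(\OS(=O)(=O)C(F)(F)F)c1ccc(O[Si](C(C)C)(C(C)C)C(C)C)c(OC)c1 | intermediate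
17 | 2-methoxy-4-(methoxyethynyl)-1-(triisopropylsilyloxy)benzene | COC#Cc1ccc(O[Si](C(C)C)(C(C)C)C(C)C)c(OC)c1 | intermediate
18 | 3,8-dimethoxy-2-[3-methoxy-4-(triisopropylsilyloxy)phenyl]-7-(3-methylbut-2-en-1-yloxy)-5-(triisopropylsilyloxy)-4H-chromen-4-one | COc1cc(-c2oc3c(OC)c(OCC=C(C)C)cc(O[Si](C(C)C)(C(C)C)C(C)C)c3c(=O)c2OC)ccc1O[Si](C(C)C)(C(C)C)C(C)C | intermediate
19 | 5-hydroxy-2-(4-hydroxy-3-methoxyphenyl)-3,8-dimethoxy-7-(3-methylbut-2-en-1-yloxy)-4H-chromen-4-one | COc1cc(-c2oc3c(OC)c(OCC=C(C)C)cc(O)c3c(=O)c2OC)ccc1O | target

## Step count and risk

Total: 12 steps. Longest linear sequence: 8 steps (steps 1 to 6, then 11 and 12); the ring B branch has 4 steps before the key step.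

**Step 11 (key step, proposed new method).**
- What may go wrong: addition of acetic acid or water to the ynol ether before it can insert, since ynol ethers are classical dehydrating agents for carboxylic acids. Other possible failures are insertion in the reverse sense, which would put methoxy on C2 and aryl on C3, decarbonylation of the acyl rhodium species, slow C–H cleavage next to the bulky silyl ether, and allylic C–H activation of the prenyl group.
- Fallback (known chemistry, the ω-methoxyacetophenone and Baker–Venkataraman sequence): it sets out from 9 and from 11 and returns at 18. Methoxymethyllithium, from tributyl(methoxymethyl)stannane and n-BuLi, is added to 9 to give 1-[2-hydroxy-3-methoxy-4-(3-methylbut-2-en-1-yloxy)-6-(triisopropylsilyloxy)phenyl]-2-methoxyethan-1-ol F1. Oxidation with MnO2 gives the ketone 1-[2-hydroxy-3-methoxy-4-(3-methylbut-2-en-1-yloxy)-6-(triisopropylsilyloxy)phenyl]-2-methoxyethan-1-one F2. Aryllithium 13, made from 11 as in step 8, is quenched with CO2 to 3-methoxy-4-(triisopropylsilyloxy)benzoic acid F3. Carbodiimide coupling of F2 with F3 gives the aryl ester 2-(methoxyacetyl)-6-methoxy-5-(3-methylbut-2-en-1-yloxy)-3-(triisopropylsilyloxy)phenyl 3-methoxy-4-(triisopropylsilyloxy)benzoate F4. LiN(SiMe3)2 then brings about the Baker–Venkataraman acyl shift to 1-[2-hydroxy-3-methoxy-4-(3-methylbut-2-en-1-yloxy)-6-(triisopropylsilyloxy)phenyl]-2-methoxy-3-[3-methoxy-4-(triisopropylsilyloxy)phenyl]propane-1,3-dione F5, and cyclodehydration with pyridinium p-toluenesulfonate in warm toluene gives 18.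

**Step 2.**
- What may go wrong: the ester groups may slow the borylation or divert it (carbonyl-assisted metalation ortho to an acetate, or reduction of an acetate by the borane formed), and the acetates may be partly hydrolysed during the oxidation.
- Fallback: it sets out from 1 and returns at 6, with acetal ethers in place of the esters. Compound 1 is converted with chloromethyl methyl ether and iPr2NEt into 2-methoxy-1,3-bis(methoxymethoxy)benzene F6. This is borylated under the same iridium catalysis to 2-[4-methoxy-3,5-bis(methoxymethoxy)phenyl]-4,4,5,5-tetramethyl-1,3,2-dioxaborolane F7 and oxidised with H2O2 and NaOH to 4-methoxy-3,5-bis(methoxymethoxy)phenol F8. Silylation with TIPSCl and imidazole gives [4-methoxy-3,5-bis(methoxymethoxy)phenoxy]triisopropylsilane F9, and HCl in methanol removes both acetals to give 6.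

**Step 5.**
- What may go wrong: a second formylation at the remaining activated position, incomplete conversion because the bis-phenoxide aggregates with magnesium, or partial loss of the silyl group on prolonged heating with amine.
- Fallback: it sets out from 6 and returns at 9, so that the formylated substrate has a single phenol with a single free ortho carbon. Diol 6 is alkylated once with 8 (K2CO3, acetone, recovered 6 recycled) to 2-methoxy-3-(3-methylbut-2-en-1-yloxy)-5-(triisopropylsilyloxy)phenol F10, and the same magnesium-mediated formylation then gives 9 directly.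

**Step 6.**
- What may go wrong: C-prenylation at the carbon between two oxygens, alkylation of both hydroxyls, or carbonate-induced loss of the silyl ether ortho to the formyl group.
- Fallback: it sets out from 7 and returns at 9. A Mitsunobu etherification with 3-methylbut-2-en-1-ol, PPh3 and diisopropyl azodicarboxylate in THF at 0 °C is used; it runs without base, alkylates the more acidic 4-hydroxyl on oxygen only, and passes through no new isolated compound.

**Step 10.**
- What may go wrong: addition of tert-butoxide to the ynol ether formed, attack of the alkoxide at silicon, or slow syn-elimination if part of 16 has the E configuration.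
- Fallback: it sets out from 11 and returns at 17 by cross-coupling instead of elimination. Bromide 11 is converted through 13 and iodine into (4-iodo-2-methoxyphenoxy)triisopropylsilane F11. Chloroacetaldehyde dimethyl acetal with three equivalents of LiNEt2 gives (methoxyethynyl)lithium F12, which ZnCl2 turns into chloro(methoxyethynyl)zinc F13. Negishi coupling of F11 with F13 under Pd(PPh3)4 (zerovalent palladium) at room temperature gives 17.

## Further compounds

F1 | step 11 | 1-[2-hydroxy-3-methoxy-4-(3-methylbut-2-en-1-yloxy)-6-(triisopropylsilyloxy)phenyl]-2-methoxyethan-1-ol (racemic) | COCC(O)c1c(O)c(OC)c(OCC=C(C)C)cc1O[Si](C(C)C)(C(C)C)C(C)C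
F2 | step 11 | 1-[2-hydroxy-3-methoxy-4-(3-methylbut-2-en-1-yloxy)-6-(triisopropylsilyloxy)phenyl]-2-methoxyethan-1-one | COCC(=O)c1c(O)c(OC)c(OCC=C(C)C)cc1O[Si](C(C)C)(C(C)C)C(C)C
F3 | step 11 | 3-methoxy-4-(triisopropylsilyloxy)benzoic acid | COc1cc(C(=O)O)ccc1O[Si](C(C)C)(C(C)C)C(C)C
F4 | step 11 | 2-(methoxyacetyl)-6-methoxy-5-(3-methylbut-2-en-1-yloxy)-3-(triisopropylsilyloxy)phenyl 3-methoxy-4-(triisopropylsilyloxy)benzoate | COCC(=O)c1c(OC(=O)c2ccc(O[Si](C(C)C)(C(C)C)C(C)C)c(OC)c2)c(OC)c(OCC=C(C)C)cc1O[Si](C(C)C)(C(C)C)C(C)C
F5 | step 11 | 1-[2-hydroxy-3-methoxy-4-(3-methylbut-2-en-1-yloxy)-6-(triisopropylsilyloxy)phenyl]-2-methoxy-3-[3-methoxy-4-(triisopropylsilyloxy)phenyl]propane-1,3-dione (racemic, enolisable) | COC(C(=O)c1ccc(O[Si](C(C)C)(C(C)C)C(C)C)c(OC)c1)C(=O)c1c(O)c(OC)c(OCC=C(C)C)cc1O[Si](C(C)C)(C(C)C)C(C)C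
F6 | step 2 | 2-methoxy-1,3-bis(methoxymethoxy)benzene | COCOc1cccc(OCOC)c1OC
F7 | step 2 | 2-[4-methoxy-3,5-bis(methoxymethoxy)phenyl]-4,4,5,5-tetramethyl-1,3,2-dioxaborolane | COCOc1cc(B2OC(C)(C)C(C)(C)O2)cc(OCOC)c1OC
F8 | step 2 | 4-methoxy-3,5-bis(methoxymethoxy)phenol | COCOc1cc(O)cc(OCOC)c1OC
F9 | step 2 | [4-methoxy-3,5-bis(methoxymethoxy)phenoxy]triisopropylsilane | COCOc1cc(O[Si](C(C)C)(C(C)C)C(C)C)cc(OCOC)c1OC
F10 | step 5 | 2-methoxy-3-(3-methylbut-2-en-1-yloxy)-5-(triisopropylsilyloxy)phenol | COc1c(O)cc(O[Si](C(C)C)(C(C)C)C(C)C)cc1OCC=C(C)C
F0 | step 6 | none | none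
F11 | step 10 | (4-iodo-2-methoxyphenoxy)triisopropylsilane | COc1cc(I)ccc1O[Si](C(C)C)(C(C)C)C(C)C
F12 | step 10 | (methoxyethynyl)lithium | [Li]C#COC
F13 | step 10 | chloro(methoxyethynyl)zinc | Cl[Zn]C#COC
A1 | alternative 1 | 5,7-dihydroxy-3,8-dimethoxy-2-[3-methoxy-4-(triisopropylsilyloxy)phenyl]-4H-chromen-4-one | COc1cc(-c2oc3c(OC)c(O)cc(O)c3c(=O)c2OC)ccc1O[Si](C(C)C)(C(C)C)C(C)C
A2 | alternative 1 | 3-methoxy-2-[3-methoxy-4-(triisopropylsilyloxy)phenyl]-5-(phenylsulfinyl)-4H-pyran-4-one (racemic at sulfur) | COc1cc(-c2occ(S(=O)c3ccccc3)c(=O)c2OC)ccc1O[Si](C(C)C)(C(C)C)C(C)C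
A3 | alternative 1 | 1,4-dimethoxy-1,3-bis(trimethylsilyloxy)buta-1,3-diene | COC=C(O[Si](C)(C)C)C=C(OC)O[Si](C)(C)C
A4 | alternative 2 | 5,7-bis(benzyloxy)-2-(4-benzyloxy-3-methoxyphenyl)-3-hydroxy-8-methoxy-4H-chromen-4-one | COc1cc(-c2oc3c(OC)c(OCc4ccccc4)cc(OCc4ccccc4)c3c(=O)c2O)ccc1OCc1ccccc1
A5 | alternative 2 | (Z)-4,6-bis(benzyloxy)-2-(4-benzyloxy-3-methoxybenzylidene)-7-methoxybenzofuran-3(2H)-one | COc1cc(/C=C2\Oc3c(OC)c(OCc4ccccc4)cc(OCc4ccccc4)c3C2=O)ccc1OCc1ccccc1
A6 | alternative 3 | 5-(tert-butyldimethylsilyloxy)-2-[4-(tert-butyldimethylsilyloxy)-3-methoxyphenyl]-3,8-dimethoxy-7-(3-methylbut-2-en-1-yloxy)-4H-chromen-4-one | COc1cc(-c2oc3c(OC)c(OCC=C(C)C)cc(O[Si](C)(C)C(C)(C)C)c3c(=O)c2OC)ccc1O[Si](C)(C)C(C)(C)C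
A7 | alternative 3 | 2-{[4-(tert-butyldimethylsilyloxy)-3-methoxybenzoyl]oxy}-6-(tert-butyldimethylsilyloxy)-3-methoxy-4-(3-methylbut-2-en-1-yloxy)benzoyl chloride | COc1cc(C(=O)Oc2c(OC)c(OCC=C(C)C)cc(O[Si](C)(C)C(C)(C)C)c2C(Cl)=O)ccc1O[Si](C)(C)C(C)(C)C
A8 | alternative 3 | (methoxymethylene)triphenylphosphorane | COC=P(c1ccccc1)(c1ccccc1)c1ccccc1
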